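A small charge of precatalyst, 0.54 mM, faces 1.0 M of substrate in your flask with 1.50 M of reagent. You asked for a quick number at 4.0 d, with the hunch that the fall slows late but keeps going.

common to all: precatalyst 0.54 mM

|  | substrate | reagent | remark | time |
|---|---|---|---|---|
| teal | 1 M | 1 M | run made earlier |  |
| grey | 1 M | 2.2 M | run made earlier |  |
| flask | 1.0 M | 1.50 M |  | 4.0 d |

| run | time / d | substrate / % | target / % |
|---|---|---|---|
| teal | 0.250 | 98.6 | 0 |
| teal | 0.625 | 91.2 | 8.9 |
| teal | 1.25 | 79.5 | 23.3 |
| teal | 3.00 | 47.0 | 53.9 |
| grey | 0.417 | 94.7 | 5.8 |
| grey | 1.04 | 78.4 | 22.4 |
| grey | 2.08 | 50.8 | 48.8 |
| grey | 3.00 | 31.9 | 70.2 |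

(each reading ± 1 percentage point)

- for target the crystals are counted in
- as a solid, counted per litre of solution: crystals
- what may be going on: catalyst intermediate C <-> free catalyst + target; substrate + catalyst intermediate A -> spent catalyst; substrate + catalyst intermediate B -> catalyst intermediate C; catalyst intermediate A <-> released group + catalyst intermediate B; crystals <-> target; reagent + free catalyst <-> catalyst intermediate A; precatalyst -> free catalyst
- the reaction counts as stopped when no species that holds the substrate changes by six tenths of a point or more over the second half of the time

- at 4.0 d, what has stopped the reaction, if anything has (forward and back rates have come level / the reagent has run out first / it is still moving / all of the substrate has reacted / no working catalyst is left)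
- share of the substrate used up at 4.0 d
- target at 4.0 d, in percent of the substrate charged

Past its start, the teal run's substrate falls at a pace that clears the whole charge in 5.37 d, and the grey run's in 4.11 d, a fall close to zero order. These two times scale as reagent to the power 0.339, so your flask gets 4.68 d. This emptying time, the days the whole substrate charge needs at the steady fall, is what I would count in.

Both runs lag their straight lines, by 0.176 d on average. So your 4.0 d holds 81.7% of an emptying time, and that is my figure for the substrate used. Substrate and target add to 101% at the teal run's last reading, so I give target the same figure. The clock ends before the emptying does, so your flask is still moving. The grey run's last stretch gives 4.87 d, so I hold my figure as high.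

The forecast, lower than my figure, says it is still moving, with 76% used and 76% target, since “catalyst is evidently still working”. The flask gives this: it is still moving, with 78.0% used and 78.0% target.

    catalyst intermediate C ⇌ free catalyst + target (K = 52.0 M, k = 14300 /h)
    substrate + catalyst intermediate A → spent catalyst (k = 0.0245 /M/h)
    substrate + catalyst intermediate B → catalyst intermediate C (k = 309 /M/h)
    catalyst intermediate A ⇌ released group + catalyst intermediate B (K = 38.2 M, k = 48.1 /h)
    crystals ⇌ target, rate k5*(cs5 - [target]) while solid is left; crystals form when [target] > cs5 (solubility = 0.620 M, k = 3.15 /h)
    reagent + free catalyst ⇌ catalyst intermediate A (K = 1.70 /M, k = 2660 /M/h)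
    precatalyst → free catalyst (k = 0.0796 /h)

Over its second half, this flask's substrate fell from 56.7% to 22.0%, a pace with an emptying time of 5.76 d, longer than the 4.68 d I carried, while spent catalyst rose from 32.1% to 45.0% of the catalyst. At that pace the 22% of substrate left is 1.27 d of work, with 48% of the reagent still there. On the neighbour read at 40 h, the same count gives 31.8% used. The computed flask there stands at 35.7%, ahead of the count.

The data are calculated for substances that don't exist.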